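The cyclohexane is disconnected at C1–C6, the bond between the bromine-bearing quaternary carbon C1 and the ring methylene C6 that sits between the two quaternary carbons (C1: CBr(CH2Cl); C2, C4: CHCl; C5: CMe(chloroethenyl)). Since C1 carries Br and CH2Cl, it is a hydrobrominated 2-(chloromethyl)allyl unit: ring-closing metathesis of a fully functionalised acyclic triene forges C1=C6 in one operation and leaves a 1-(chloromethyl)cyclohexene, ready for Markovnikov HBr addition. The precursor already holds both secondary chlorides and the C5 quaternary centre, set by two organocatalytic chlorinations and a chirality-transferring Claisen rearrangement whose relay carbinol is expelled as but-1-ene in the ring closure.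

Key step: step 11

Remark: the antipodes named for the ligand in step 3 and for the amine catalysts in steps 5 and 7 are those expected to give the configurations drawn; if the sense of induction were the opposite, the mirror-image ligand or catalyst would be used and nothing else would change.

Step 1
Reactants: 1 (E)-3-methylpent-2-en-4-yn-1-ol
Product: 3 (2E,4E)-5-chloro-3-methylpenta-2,4-dien-1-ol, via alkenylzirconocene 2 (not isolated)
Conditions: Cp2Zr(H)Cl (2.3 equiv), THF, rt; then NCS, 0 °C
Reagents that add atoms: N-chlorosuccinimide, O=C1CCC(=O)N1Cl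
Why: Hydrozirconation–halogenolysis: the first equivalent of Cp2Zr(H)Cl is consumed by the hydroxyl group, the second adds Zr–H syn across the terminal alkyne with zirconium on the terminal carbon, and NCS cleaves the C–Zr bond with retention, which should give the (E)-chloroalkene and leave the trisubstituted alkene untouched.

Step 2
Reactants: 3 (2E,4E)-5-chloro-3-methylpenta-2,4-dien-1-ol
Product: 4 (2E,4E)-5-chloro-3-methylpenta-2,4-dienal
Conditions: MnO2 (excess), CH2Cl2, rt
Reagents that add atoms: none
Why: MnO2 oxidation is selective for the dienylic primary alcohol and should not isomerise either alkene.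

Step 3
Reactants: 4 (2E,4E)-5-chloro-3-methylpenta-2,4-dienal
Product: 5 (3S,4E,6E)-7-chloro-5-methylhepta-4,6-dien-3-ol
Conditions: Et2Zn, (−)-MIB [(2S)-3-exo-morpholinoisoborneol, 5 mol%], toluene/hexane, 0 °C; aq NH4Cl
Reagents that add atoms: diethylzinc, CC[Zn]CC
Why: Amino-alcohol-catalysed enantioselective 1,2-addition of a dialkylzinc to an enal; the ligand selects the aldehyde face and should give the (S)-carbinol, the only source of absolute configuration for the quaternary carbon.

Step 4
Reactants: 5 (3S,4E,6E)-7-chloro-5-methylhepta-4,6-dien-3-ol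
Product: 7 (3S,4E)-3-[(E)-2-chloroethenyl]-3-methylhept-4-enal, via allyl vinyl ether 6 (not isolated)
Conditions: butyl vinyl ether, Pd(TFA)2 (2 mol%), 4,7-diphenyl-1,10-phenanthroline, Et3N, 75 °C; then xylene, 140 °C
Reagents that add atoms: butyl vinyl ether, C=COCCCC
Why: Transfer vinylation followed by an aliphatic Claisen rearrangement through the chair with the ethyl group equatorial (the other chair has a 1,3-diaxial ethyl/methyl clash), so the C–O stereocentre should be relayed fully to the new quaternary carbon (S) and the new alkene should be E.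

Step 5
Reactants: 7 (3S,4E)-3-[(E)-2-chloroethenyl]-3-methylhept-4-enal
Product: 8 (2R,3S,4E)-2-chloro-3-[(E)-2-chloroethenyl]-3-methylhept-4-enal
Conditions: NCS, (2S,5S)-2,5-diphenylpyrrolidine (10 mol%), CH2Cl2, 0 °C to rt; used without chromatography
Reagents that add atoms: N-chlorosuccinimide, O=C1CCC(=O)N1Cl
Why: Enamine-catalysed α-chlorination of an aldehyde, a reaction that works well for neopentyl-type aldehydes; the C2-symmetric amine, not the neighbouring quaternary carbon, selects the enamine face and should set C2 as R.

Step 6
Reactants: 8 (2R,3S,4E)-2-chloro-3-[(E)-2-chloroethenyl]-3-methylhept-4-enal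
Product: 9 (2E,4S,5S,6E)-4-chloro-5-[(E)-2-chloroethenyl]-5-methylnona-2,6-dienal
Conditions: Ph3P=CHCHO, toluene, 50 °C
Reagents that add atoms: (triphenylphosphoranylidene)acetaldehyde, O=CC=P(c1ccccc1)(c1ccccc1)c1ccccc1
Why: Wittig olefination with a stabilised, weakly basic ylide should give the (E)-enal without epimerising the α-chloro aldehyde.

Step 7
Reactants: 9 (2E,4S,5S,6E)-4-chloro-5-[(E)-2-chloroethenyl]-5-methylnona-2,6-dienal
Product: 11 (2R,4S,5S,6E)-2,4-dichloro-5-[(E)-2-chloroethenyl]-5-methylnon-6-enal, via saturated chloro aldehyde 10 (not isolated)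
Conditions: (2R,5R)-5-benzyl-2-tert-butyl-3-methylimidazolidin-4-one·TFA (20 mol%), Hantzsch ester (diethyl 2,6-dimethyl-1,4-dihydropyridine-3,5-dicarboxylate), EtOAc, −30 °C; then 2,3,4,5,6,6-hexachlorocyclohexa-2,4-dien-1-one, −40 °C
Reagents that add atoms: 2,3,4,5,6,6-hexachlorocyclohexa-2,4-dien-1-one, O=C1C(Cl)=C(Cl)C(Cl)=C(Cl)C1(Cl)Cl
Why: Iminium–enamine organocascade (formal asymmetric addition of HCl across an enal): the dihydropyridine delivers hydride to C3 of the iminium ion and the resulting enamine is chlorinated on the face fixed by the imidazolidinone, which should set C2 as R independently of the C4 chloride.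

Step 8
Reactants: 11 (2R,4S,5S,6E)-2,4-dichloro-5-[(E)-2-chloroethenyl]-5-methylnon-6-enal
Product: 12 (3R,5S,6S,7E)-1,3,5-trichloro-6-[(E)-2-chloroethenyl]-6-methyldec-7-en-2-ol (both C2 epimers)
Conditions: ICH2Cl, MeLi·LiBr, THF, −78 °C (Barbier mode); AcOH, −78 °C
Reagents that add atoms: chloroiodomethane, ClCI
Why: Chloromethyllithium formed by iodine–lithium exchange in the presence of the aldehyde adds to the carbonyl faster than it decomposes, and the cold acidic quench should prevent epoxide closure; the carbinol configuration does not matter because it is oxidised next.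

Step 9
Reactants: 12 (3R,5S,6S,7E)-1,3,5-trichloro-6-[(E)-2-chloroethenyl]-6-methyldec-7-en-2-ol
Product: 13 (3R,5S,6S,7E)-1,3,5-trichloro-6-[(E)-2-chloroethenyl]-6-methyldec-7-en-2-one
Conditions: Dess–Martin periodinane, CH2Cl2, 0 °C to rt
Reagents that add atoms: none
Why: Dess–Martin oxidation is neutral and should give the α,α'-dichloro ketone without epimerising C3.

Step 10
Reactants: 13 (3R,5S,6S,7E)-1,3,5-trichloro-6-[(E)-2-chloroethenyl]-6-methyldec-7-en-2-one
Product: 14 (3R,5S,6S,7E)-3,5-dichloro-6-[(E)-2-chloroethenyl]-2-(chloromethyl)-6-methyldeca-1,7-diene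
Conditions: Cp2Ti(μ-Cl)(μ-CH2)AlMe2, pyridine (cat.), THF/toluene, −40 to 0 °C
Reagents that add atoms: Tebbe reagent, C[Al-]1(C)C[Ti](C2C=CC=C2)(C2C=CC=C2)[Cl+]1
Why: Tebbe olefination through a titanium methylidene and an oxatitanacyclobutane is non-basic, so the enolisable dichloro ketone should be methylenated without epimerisation or Favorskii-type chemistry.

Step 11
Reactants: 14 (3R,5S,6S,7E)-3,5-dichloro-6-[(E)-2-chloroethenyl]-2-(chloromethyl)-6-methyldeca-1,7-diene
Product: 15 (3S,4S,6R)-4,6-dichloro-3-[(E)-2-chloroethenyl]-1-(chloromethyl)-3-methylcyclohex-1-ene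
Conditions: second-generation Hoveyda–Grubbs catalyst RuCl2(H2IMes)(=CH-C6H4-2-OiPr) (10 mol%), toluene (5 mM), 80 °C, Ar sparge
Reagents that add atoms: none
Why: Ring-closing olefin metathesis by the metallacyclobutane mechanism: the ruthenium alkylidene takes up the butenyl arm on the quaternary carbon, forms a ruthenacyclobutane with the 2-(chloromethyl)allyl alkene and expels but-1-ene, so that the new C=C bond of the cyclohexene is the C1–C6 bond of the target. The closest known reaction type is RCM of a 1,7-diene with one gem-disubstituted partner to a trisubstituted cyclohexene, which tolerates allylic chlorides. The six-membered ring is closed by joining the two inner alkene carbons of the 1,7-diene, with loss of a volatile alkene as the driving force. No stereocentre is formed, and the three existing ones are not touched under these neutral conditions. The step needs chemoselectivity between the butenyl and the chloroethenyl groups on the quaternary carbon, and this is secured because the electron-poor chloroalkene reacts far more slowly and would lead to an unproductive chlorocarbene. High dilution and removal of butene should suppress oligomerisation.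

Step 12
Reactants: 15 (3S,4S,6R)-4,6-dichloro-3-[(E)-2-chloroethenyl]-1-(chloromethyl)-3-methylcyclohex-1-ene
Product: 16 (1R,2R,4S,5S)-1-bromo-2,4-dichloro-1-(chloromethyl)-5-[(E)-2-chloroethenyl]-5-methylcyclohexane
Conditions: HBr (g), CH2Cl2, BHT (cat.), dark, −40 to 0 °C
Reagents that add atoms: hydrogen bromide, Br
Why: Ionic Markovnikov hydrobromination: protonation at the ring CH places the positive charge on the CH2Cl-bearing carbon, and bromide should add anti in the trans-diaxial sense through the chair that keeps both ring chlorides equatorial, giving axial Br and equatorial CH2Cl (also the more stable epimer, since the other would place CH2Cl syn-axial to the chloroethenyl group); the deactivated chloroalkene should not react and the inhibitor suppresses the radical anti-Markovnikov chain.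

Compound list
1 | (E)-3-methylpent-2-en-4-yn-1-ol | C#C/C(C)=C/CO | starting material
2 | C,O-bis(chlorozirconocenyl) derivative of (2E,4E)-3-methylpenta-2,4-dien-1-ol (alkenylzirconocene) | Cl[Zr](C1C=CC=C1)(C1C=CC=C1)/C=C/C(C)=C/CO[Zr](Cl)(C1C=CC=C1)C1C=CC=C1 | intermediate (not isolated)
3 | (2E,4E)-5-chloro-3-methylpenta-2,4-dien-1-ol | Cl/C=C/C(C)=C/CO | intermediate
4 | (2E,4E)-5-chloro-3-methylpenta-2,4-dienal | Cl/C=C/C(C)=C/C=O | intermediate
5 | (3S,4E,6E)-7-chloro-5-methylhepta-4,6-dien-3-ol | CC[C@H](O)/C=C(\C)/C=C/Cl | intermediate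
6 | (1E,3E,5S)-1-chloro-5-(ethenyloxy)-3-methylhepta-1,3-diene | CC[C@H](OC=C)/C=C(\C)/C=C/Cl | intermediate (not isolated)
7 | (3S,4E)-3-[(E)-2-chloroethenyl]-3-methylhept-4-enal | C[C@@](/C=C/CC)(CC=O)/C=C/Cl | intermediate
8 | (2R,3S,4E)-2-chloro-3-[(E)-2-chloroethenyl]-3-methylhept-4-enal | C[C@@](/C=C/CC)([C@@H](Cl)C=O)/C=C/Cl | intermediate
9 | (2E,4S,5S,6E)-4-chloro-5-[(E)-2-chloroethenyl]-5-methylnona-2,6-dienal | C[C@@](/C=C/CC)([C@@H](Cl)/C=C/C=O)/C=C/Cl | intermediate
10 | (4S,5S,6E)-4-chloro-5-[(E)-2-chloroethenyl]-5-methylnon-6-enal | C[C@@](/C=C/CC)([C@@H](Cl)CCC=O)/C=C/Cl | intermediate (not isolated)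
11 | (2R,4S,5S,6E)-2,4-dichloro-5-[(E)-2-chloroethenyl]-5-methylnon-6-enal | C[C@@](/C=C/CC)([C@@H](Cl)C[C@@H](Cl)C=O)/C=C/Cl | intermediate
12 | (3R,5S,6S,7E)-1,3,5-trichloro-6-[(E)-2-chloroethenyl]-6-methyldec-7-en-2-ol, both C2 epimers | C[C@@](/C=C/CC)([C@@H](Cl)C[C@@H](Cl)C(O)CCl)/C=C/Cl | intermediate
13 | (3R,5S,6S,7E)-1,3,5-trichloro-6-[(E)-2-chloroethenyl]-6-methyldec-7-en-2-one | C[C@@](/C=C/CC)([C@@H](Cl)C[C@@H](Cl)C(=O)CCl)/C=C/Cl | intermediate
14 | (3R,5S,6S,7E)-3,5-dichloro-6-[(E)-2-chloroethenyl]-2-(chloromethyl)-6-methyldeca-1,7-diene | C[C@@](/C=C/CC)([C@@H](Cl)C[C@@H](Cl)C(=C)CCl)/C=C/Cl | intermediate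
15 | (3S,4S,6R)-4,6-dichloro-3-[(E)-2-chloroethenyl]-1-(chloromethyl)-3-methylcyclohex-1-ene | C[C@@]1([C@@H](Cl)C[C@@H](Cl)C(CCl)=C1)/C=C/Cl | intermediate
16 | (1R,2R,4S,5S)-1-bromo-2,4-dichloro-1-(chloromethyl)-5-[(E)-2-chloroethenyl]-5-methylcyclohexane | C[C@@]1(/C=C/Cl)C[C@@](Br)(CCl)[C@H](Cl)C[C@@H]1Cl | target

Total step count: 12. Longest linear sequence: 12 steps (fully linear from 1).

Steps most likely to fail

Step 12. Protonation of the ring alkene may be too slow because two β-chlorines destabilise the developing tertiary cation. Acid-promoted ionisation and transposition of the allylic chlorides, the radical anti-Markovnikov chain, or bromide delivery with poor facial control could then compete. The fallback sets out from 15 and comes back at 16 in one step by cobalt-hydride hydrogen-atom-transfer hydrobromination (Co(acac)2 cat., t-BuOOH, Et3SiH, TsBr, CH2Cl2/n-PrOH, rt). This generates the tertiary radical at C1 regardless of the inductive effect and transfers bromine from tosyl bromide. If both C1 epimers form, brief exposure to catalytic ZnBr2 should enrich 16, the epimer with equatorial CH2Cl. No new compound is made.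

Step 11. The ruthenium carbene may fail to load on either hindered alkene (the butenyl arm on a quaternary carbon, or the gem-disubstituted alkene flanked by allylic chlorides), so the catalyst may decay before ring closure. The fallback re-cuts the diene and does not merely change the catalyst; it sets out from 13 and comes back at 15. Ketone 13 is ozonised at −78 °C (O3, CH2Cl2/MeOH, then Me2S); the electron-rich butenyl alkene should react far faster than the chloroalkene, giving keto aldehyde (2R,3S,5R)-3,5,7-trichloro-2-[(E)-2-chloroethenyl]-2-methyl-6-oxoheptanal F1. Both carbonyl groups are methylenated with Cp2Ti(μ-Cl)(μ-CH2)AlMe2 (3 equiv) to give triene (3S,4S,6R)-4,6-dichloro-3-[(E)-2-chloroethenyl]-7-(chloromethyl)-3-methylocta-1,7-diene F2. Its unhindered vinyl group is the loading site for the same ruthenium catalyst, and ring closure with loss of ethene should give 15.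

Step 7. The C4 configuration may be lost through γ-deprotonation of the iminium ion (dienamine formation) before hydride transfer, or the enamine may be diverted into intramolecular alkylation. The fallback separates the two events and avoids the iminium ion; it sets out from 9 and comes back at 11. Conjugate reduction of 9 with [(Ph3P)CuH]6 in wet benzene at rt gives 10, which is isolated. Chlorination of 10 as in step 5 (NCS, (2S,5S)-2,5-diphenylpyrrolidine, CH2Cl2) then gives 11. No new compound is made.

Further compounds
F0 | step 12 | none | none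
F1 | step 11 | (2R,3S,5R)-3,5,7-trichloro-2-[(E)-2-chloroethenyl]-2-methyl-6-oxoheptanal | C[C@@](C=O)([C@@H](Cl)C[C@@H](Cl)C(=O)CCl)/C=C/Cl
F2 | step 11 | (3S,4S,6R)-4,6-dichloro-3-[(E)-2-chloroethenyl]-7-(chloromethyl)-3-methylocta-1,7-diene | C[C@@](C=C)([C@@H](Cl)C[C@@H](Cl)C(=C)CCl)/C=C/Cl
F0 | step 7 | none | none
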